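**Retrosynthetic overview**
1. 24 ⇐ 21 (TES→Ac exchange, TBS removal) ⇐ 19 + CO2: the O–C(=O) unit of the lactone is carbon dioxide. The C15–C16 bond comes from Cu-catalysed carboxylation of a C15 alkenylboronate, the O–C2 bond from SN2 lactonisation onto a C2 allylic phosphate with inversion.
2. Enabling feature: the lactone carbonyl C16 hangs on the 1,1-disubstituted vinyl carbon C15 (exocyclic on ring carbon C1), and the lactone oxygen sits on C2, which is 1,3 to C15 and allylic to the C3=C4 alkene of the 14-membered ring. A C15 alkenyl-metal and a C2 allylic electrophile therefore bracket exactly one CO2.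
3. 19 ⇐ 18 ⇐ 16: the C1–C2 bond and the carbocycle come from intramolecular allylboration of a 2-boryl allylboronate (Pt diboration of a terminal allene) onto the C2 enal. This sets C1, gives the 2-epi alcohol and leaves B(pin) on C15.
4. 15 ⇐ three iterative, catalyst-controlled vinylogous Mukaiyama aldol additions of one senecioyl-morpholine dienolate (C13–C14, C9–C10, C5–C6; they set C14, C10, C6 and the three E-alkenes), starting from 3-(trimethylsilyl)propynal; the allene comes from a Crabbé homologation.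
5. Ring order: 14-membered carbocycle first (step 14), α-methylene-γ-lactone second (step 16).

Key step: step 16

Remark: cembrane numbering is used for the macrocycles (ring C1–C14, exocyclic C15(=C17H2) on C1, lactone carbonyl C16, which is absent in the "16-nor" intermediates, methyls on C4, C8, C12).
Remark: the aldol catalyst is the dimeric bisphosphoramide made from two N,N'-dimethyl-1,1'-binaphthyl-2,2'-diamine phosphoramide units on an N,N'-dimethylpentane-1,5-diamine linker; its (S,S)-enantiomer is assumed to deliver Si-face attack (S carbinols), and the antipode would be used if the sense is the opposite.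

**Route**

Step 1
Reactants: 1 3-methylbut-2-enoyl chloride; 2 morpholine
Product: 3 4-(3-methylbut-2-enoyl)morpholine
Conditions: Et3N, CH2Cl2, 0 °C to rt
Reagents that add atoms: none
Why: N-acylation of a secondary amine by an acid chloride (amide formation) should be clean and creates no stereocentre.

Step 2
Reactants: 3 4-(3-methylbut-2-enoyl)morpholine
Product: 4 (Z)-4-[1-(tert-butyldimethylsilyloxy)-3-methylbuta-1,3-dien-1-yl]morpholine
Conditions: KHMDS, THF, −78 °C; TBSCl, −78 °C to rt
Reagents that add atoms: tert-butyldimethylsilyl chloride, CC(C)(C)[Si](C)(C)Cl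
Why: γ-deprotonation of the β,β-dimethyl enamide gives the extended dienolate, and its O-silylation should furnish the N,O-silyl dienyl ketene acetal (vinylogous enolate silylation).

Step 3
Reactants: 5 3-(trimethylsilyl)prop-2-ynal; 4 silyl dienolate
Product: 6 (S,E)-5-hydroxy-3-methyl-1-(morpholin-4-yl)-7-(trimethylsilyl)hept-2-en-6-yn-1-one
Conditions: SiCl4 (1.1 equiv), (S,S)-bisphosphoramide catalyst (5 mol %), i-Pr2NEt (10 mol %), CH2Cl2, −78 °C; aq NaHCO3
Reagents that add atoms: none
Why: vinylogous Mukaiyama aldol addition under Lewis-base-activated SiCl4 catalysis, in which γ-attack of the dienolate should give the E-enamide and the chiral phosphoramide-bound silicon cation differentiates the aldehyde faces to set the carbinol (future C14) as S.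

Step 4
Reactants: 6 silyl alkyne
Product: 7 (S,E)-5-hydroxy-3-methyl-1-(morpholin-4-yl)hept-2-en-6-yn-1-one
Conditions: K2CO3 (cat.), MeOH, 0 °C to rt
Reagents that add atoms: none
Why: methoxide-mediated protodesilylation of the alkynylsilane should leave the carbinol and the enamide untouched.

Step 5
Reactants: 7 terminal alkyne
Product: 8 (S,E)-5-hydroxy-3-methyl-1-(morpholin-4-yl)octa-2,6,7-trien-1-one
Conditions: (CH2O)n, CuI, Cy2NH, 1,4-dioxane, reflux
Reagents that add atoms: paraformaldehyde (as formaldehyde), C=O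
Why: Crabbé homologation (aminomethylation of the copper acetylide, then Cu-mediated 1,5-hydride shift with loss of imine) should convert the terminal alkyne into the terminal allene without involving the adjacent carbinol centre.

Step 6
Reactants: 8 α-allenol
Product: 9 (S,E)-3-methyl-1-(morpholin-4-yl)-5-(triethylsilyloxy)octa-2,6,7-trien-1-one
Conditions: TESCl, imidazole, DMF, 0 °C to rt
Reagents that add atoms: chlorotriethylsilane, CC[Si](CC)(CC)Cl
Why: standard O-silylation of a secondary alcohol, chosen so that this oxygen can later be freed in the presence of a TBS ether.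

Step 7
Reactants: 9 TES ether amide
Product: 10 (S,E)-3-methyl-5-(triethylsilyloxy)octa-2,6,7-trienal
Conditions: DIBAL-H, THF, −78 °C; aq Rochelle salt
Reagents that add atoms: none
Why: partial reduction of the morpholine amide, in which one hydride addition gives a chelated tetrahedral aluminium hemiaminal that should release the enal only on work-up.

Step 8
Reactants: 10 enal; 4 silyl dienolate
Product: 11 (2E,5S,6E,9S)-5-hydroxy-3,7-dimethyl-1-(morpholin-4-yl)-9-(triethylsilyloxy)dodeca-2,6,10,11-tetraen-1-one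
Conditions: SiCl4 (1.1 equiv), (S,S)-bisphosphoramide catalyst (5 mol %), i-Pr2NEt (10 mol %), CH2Cl2, −78 °C; aq NaHCO3
Reagents that add atoms: none
Why: second vinylogous Mukaiyama aldol addition, in which the existing centre is 1,5-remote so the catalyst alone should set the new carbinol (future C10) as S while γ-attack gives the second E-alkene.

Step 9
Reactants: 11 hydroxy amide
Product: 12 (2E,5S,6E,9S)-3,7-dimethyl-1-(morpholin-4-yl)-5,9-bis(triethylsilyloxy)dodeca-2,6,10,11-tetraen-1-one
Conditions: TESCl, imidazole, DMF, 0 °C to rt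
Reagents that add atoms: chlorotriethylsilane, CC[Si](CC)(CC)Cl
Why: standard O-silylation of the new allylic alcohol with the same group as on the first carbinol, since both become acetates later.

Step 10
Reactants: 12 bis-TES amide
Product: 13 (2E,5S,6E,9S)-3,7-dimethyl-5,9-bis(triethylsilyloxy)dodeca-2,6,10,11-tetraenal
Conditions: DIBAL-H, THF, −78 °C; aq Rochelle salt
Reagents that add atoms: none
Why: partial reduction of the morpholine amide through the stable tetrahedral aluminium hemiaminal should again stop at the enal.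

Step 11
Reactants: 13 enal; 4 silyl dienolate
Product: 14 (2E,5S,6E,9S,10E,13S)-5-hydroxy-3,7,11-trimethyl-1-(morpholin-4-yl)-9,13-bis(triethylsilyloxy)hexadeca-2,6,10,14,15-pentaen-1-one
Conditions: SiCl4 (1.1 equiv), (S,S)-bisphosphoramide catalyst (5 mol %), i-Pr2NEt (10 mol %), CH2Cl2, −78 °C; aq NaHCO3
Reagents that add atoms: none
Why: third vinylogous Mukaiyama aldol addition, catalyst-controlled as before, should set the last carbinol (future C6) as S and the third E-alkene.

Step 12
Reactants: 14 hydroxy amide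
Product: 15 (2E,5S,6E,9S,10E,13S)-5-(tert-butyldimethylsilyloxy)-3,7,11-trimethyl-1-(morpholin-4-yl)-9,13-bis(triethylsilyloxy)hexadeca-2,6,10,14,15-pentaen-1-one
Conditions: TBSCl, imidazole, DMF, rt
Reagents that add atoms: tert-butyldimethylsilyl chloride, CC(C)(C)[Si](C)(C)Cl
Why: O-silylation with the more robust TBS group marks the oxygen that stays a free hydroxyl in the target.

Step 13
Reactants: 15 allenyl amide
Product: 16 (2E,5S,6E,9S,10E,13S,14Z)-5-(tert-butyldimethylsilyloxy)-3,7,11-trimethyl-1-(morpholin-4-yl)-15,16-bis(4,4,5,5-tetramethyl-1,3,2-dioxaborolan-2-yl)-9,13-bis(triethylsilyloxy)hexadeca-2,6,10,14-tetraen-1-one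
Conditions: B2pin2, Pt(dba)2 (5 mol %), PCy3 (6 mol %), toluene, 50 °C
Reagents that add atoms: bis(pinacolato)diboron, CC1(C)OB(OC1(C)C)B1OC(C)(C)C(C)(C)O1
Why: Pt(0)-catalysed cis-diboration of an allene, in which the bulky phosphine and the branched silyloxy substituent should direct the B–B unit onto the terminal C=C from the face away from the substituent, placing one boron on the central carbon, one on the CH2 terminus and the chain cis to CH2B (14Z).

Step 14
Reactants: 16 bis-boronate amide
Product: 18 (1R,2R,3E,6S,7E,10S,11E,14S)-6-(tert-butyldimethylsilyloxy)-15-(4,4,5,5-tetramethyl-1,3,2-dioxaborolan-2-yl)-10,14-bis(triethylsilyloxy)-16-norcembra-3,7,11,15(17)-tetraen-2-ol, via bis-boryl enal 17 (not isolated)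
Conditions: DIBAL-H, toluene, −78 °C; aq Rochelle salt, 0 °C; then toluene (0.002 M), 70 °C; aq NaHCO3
Reagents that add atoms: none
Why: after amide-to-enal reduction the allylboronate should add to the aldehyde through a Zimmerman–Traxler chair (intramolecular allylboration closing the 14-membered ring), where the Z γ-substituent gives the C1/C2 syn relationship (2R), A(1,3) strain in the Z-allyl unit (H-14 eclipsed, new bond anti to the C13 chain) sets C1, and the vinylic B(pin) on C15 is left as the handle.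

Step 15
Reactants: 18 macrocyclic alcohol
Product: 19 diethyl (1S,2R,3E,6S,7E,10S,11E,14S)-6-(tert-butyldimethylsilyloxy)-15-(4,4,5,5-tetramethyl-1,3,2-dioxaborolan-2-yl)-10,14-bis(triethylsilyloxy)-16-norcembra-3,7,11,15(17)-tetraen-2-yl phosphate
Conditions: (EtO)2P(O)Cl, N-methylimidazole, CH2Cl2, 0 °C
Reagents that add atoms: diethyl chlorophosphate, CCOP(=O)(Cl)OCC
Why: O-phosphorylation proceeds with retention at C2 and should turn the aldehyde-derived oxygen into a leaving group that can still be handled.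

Step 16
Reactants: 19 alkenylboronate allylic phosphate
Product: 21 (1R,2S,3E,6S,7E,10S,11E,14S)-6-(tert-butyldimethylsilyloxy)-10,14-bis(triethylsilyloxy)cembra-3,7,11,15(17)-tetraen-16,2-olide, via potassium acrylate 20 (not isolated)
Conditions: (IPr)CuCl (10 mol %), KOt-Bu (1.1 equiv), CO2 (1 atm), THF (0.01 M), 65 °C; then DMF, 60 °C
Reagents that add atoms: carbon dioxide, O=C=O
Why: t-BuO–Cu(IPr) should transmetallate the C15 alkenyl–B(pin) and the alkenylcopper insert CO2, so that the new C15–C16 bond appears as potassium acrylate 20 and the alkoxide regenerates the catalyst. The carboxylate oxygen then displaces the diethyl phosphate on C2 from the rear (SN2), forming the O–C2 bond and closing the γ-lactone in a 5-exo-tet mode onto the preformed 14-membered ring (SN2' attack at C4 would need a seven-membered ring). The closest known reaction types are the NHC–copper-catalysed carboxylation of aryl- and alkenylboronic esters with CO2 and the alkylation of carboxylate salts by allylic electrophiles. The only stereocentre that changes is C2, inverted from R to S by the backside displacement while C1 is untouched, so the 1,2-syn precursor should give the trans-fused lactone. The step needs CO2 insertion to outrun copper-mediated allylic substitution of the phosphate and SN2 to outrun ionisation; CO2 saturation, high dilution, the five-membered intramolecular transition state and the absence of any π-allyl-forming metal should secure this, and the silyl ethers and other allylic C–O bonds are inert.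

Step 17
Reactants: 21 tris-silyl lactone
Product: 22 (1S,2S,3E,6S,7E,10S,11E,14S)-6-(tert-butyldimethylsilyloxy)-10,14-dihydroxycembra-3,7,11,15(17)-tetraen-16,2-olide
Conditions: PPTS, MeOH/CH2Cl2, 0 °C to rt
Reagents that add atoms: none
Why: acid-catalysed methanolysis should remove the two TES ethers much faster than the bulkier TBS ether (selective desilylation).

Step 18
Reactants: 22 diol
Product: 23 (1S,2S,3E,6S,7E,10S,11E,14S)-10,14-diacetoxy-6-(tert-butyldimethylsilyloxy)cembra-3,7,11,15(17)-tetraen-16,2-olide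
Conditions: Ac2O, pyridine, DMAP (cat.), CH2Cl2, 0 °C to rt
Reagents that add atoms: acetic anhydride, CC(=O)OC(C)=O
Why: DMAP-catalysed acetylation should esterify both secondary alcohols, including the hindered C14 hydroxyl.

Step 19
Reactants: 23 diacetate TBS ether
Product: 24 CNP0418981.1, (1S,2S,3E,6S,7E,10S,11E,14S)-10,14-diacetoxy-6-hydroxycembra-3,7,11,15(17)-tetraen-16,2-olide
Conditions: HF·pyridine, pyridine, THF, 0 °C to rt
Reagents that add atoms: none
Why: buffered fluoride cleavage of the TBS ether is non-basic and should spare the acetates and the α-methylene lactone.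

**Compound list**
1 | 3-methylbut-2-enoyl chloride | CC(C)=CC(=O)Cl | starting material
2 | morpholine | C1COCCN1 | starting material
3 | 4-(3-methylbut-2-enoyl)morpholine | CC(C)=CC(=O)N1CCOCC1 | intermediate
4 | (Z)-4-[1-(tert-butyldimethylsilyloxy)-3-methylbuta-1,3-dien-1-yl]morpholine | C=C(C)/C=C(\O[Si](C)(C)C(C)(C)C)N1CCOCC1 | intermediate
5 | 3-(trimethylsilyl)prop-2-ynal | C[Si](C)(C)C#CC=O | starting material
6 | (S,E)-5-hydroxy-3-methyl-1-(morpholin-4-yl)-7-(trimethylsilyl)hept-2-en-6-yn-1-one | C[Si](C)(C)C#C[C@@H](O)C/C(C)=C/C(=O)N1CCOCC1 | intermediate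
7 | (S,E)-5-hydroxy-3-methyl-1-(morpholin-4-yl)hept-2-en-6-yn-1-one | C#C[C@@H](O)C/C(C)=C/C(=O)N1CCOCC1 | intermediate
8 | (S,E)-5-hydroxy-3-methyl-1-(morpholin-4-yl)octa-2,6,7-trien-1-one | C=C=C[C@@H](O)C/C(C)=C/C(=O)N1CCOCC1 | intermediate
9 | (S,E)-3-methyl-1-(morpholin-4-yl)-5-(triethylsilyloxy)octa-2,6,7-trien-1-one | C=C=C[C@@H](O[Si](CC)(CC)CC)C/C(C)=C/C(=O)N1CCOCC1 | intermediate
10 | (S,E)-3-methyl-5-(triethylsilyloxy)octa-2,6,7-trienal | C=C=C[C@@H](O[Si](CC)(CC)CC)C/C(C)=C/C=O | intermediate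
11 | (2E,5S,6E,9S)-5-hydroxy-3,7-dimethyl-1-(morpholin-4-yl)-9-(triethylsilyloxy)dodeca-2,6,10,11-tetraen-1-one | C=C=C[C@@H](O[Si](CC)(CC)CC)C/C(C)=C/[C@@H](O)C/C(C)=C/C(=O)N1CCOCC1 | intermediate
12 | (2E,5S,6E,9S)-3,7-dimethyl-1-(morpholin-4-yl)-5,9-bis(triethylsilyloxy)dodeca-2,6,10,11-tetraen-1-one | C=C=C[C@@H](O[Si](CC)(CC)CC)C/C(C)=C/[C@@H](O[Si](CC)(CC)CC)C/C(C)=C/C(=O)N1CCOCC1 | intermediate
13 | (2E,5S,6E,9S)-3,7-dimethyl-5,9-bis(triethylsilyloxy)dodeca-2,6,10,11-tetraenal | C=C=C[C@@H](O[Si](CC)(CC)CC)C/C(C)=C/[C@@H](O[Si](CC)(CC)CC)C/C(C)=C/C=O | intermediate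
14 | (2E,5S,6E,9S,10E,13S)-5-hydroxy-3,7,11-trimethyl-1-(morpholin-4-yl)-9,13-bis(triethylsilyloxy)hexadeca-2,6,10,14,15-pentaen-1-one | C=C=C[C@@H](O[Si](CC)(CC)CC)C/C(C)=C/[C@@H](O[Si](CC)(CC)CC)C/C(C)=C/[C@@H](O)C/C(C)=C/C(=O)N1CCOCC1 | intermediate
15 | (2E,5S,6E,9S,10E,13S)-5-(tert-butyldimethylsilyloxy)-3,7,11-trimethyl-1-(morpholin-4-yl)-9,13-bis(triethylsilyloxy)hexadeca-2,6,10,14,15-pentaen-1-one | C=C=C[C@@H](O[Si](CC)(CC)CC)C/C(C)=C/[C@@H](O[Si](CC)(CC)CC)C/C(C)=C/[C@@H](O[Si](C)(C)C(C)(C)C)C/C(C)=C/C(=O)N1CCOCC1 | intermediate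
16 | (2E,5S,6E,9S,10E,13S,14Z)-5-(tert-butyldimethylsilyloxy)-3,7,11-trimethyl-1-(morpholin-4-yl)-15,16-bis(4,4,5,5-tetramethyl-1,3,2-dioxaborolan-2-yl)-9,13-bis(triethylsilyloxy)hexadeca-2,6,10,14-tetraen-1-one | CC1(C)OB(OC1(C)C)C/C(B1OC(C)(C)C(C)(C)O1)=C\[C@@H](O[Si](CC)(CC)CC)C/C(C)=C/[C@@H](O[Si](CC)(CC)CC)C/C(C)=C/[C@@H](O[Si](C)(C)C(C)(C)C)C/C(C)=C/C(=O)N1CCOCC1 | intermediate
17 | (2E,5S,6E,9S,10E,13S,14Z)-5-(tert-butyldimethylsilyloxy)-3,7,11-trimethyl-15,16-bis(4,4,5,5-tetramethyl-1,3,2-dioxaborolan-2-yl)-9,13-bis(triethylsilyloxy)hexadeca-2,6,10,14-tetraenal | CC1(C)OB(OC1(C)C)C/C(B1OC(C)(C)C(C)(C)O1)=C\[C@@H](O[Si](CC)(CC)CC)C/C(C)=C/[C@@H](O[Si](CC)(CC)CC)C/C(C)=C/[C@@H](O[Si](C)(C)C(C)(C)C)C/C(C)=C/C=O | intermediate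
18 | (1R,2R,3E,6S,7E,10S,11E,14S)-6-(tert-butyldimethylsilyloxy)-15-(4,4,5,5-tetramethyl-1,3,2-dioxaborolan-2-yl)-10,14-bis(triethylsilyloxy)-16-norcembra-3,7,11,15(17)-tetraen-2-ol | C=C(B1OC(C)(C)C(C)(C)O1)[C@@H]2[C@H](O)/C=C(\C)C[C@H](O[Si](C)(C)C(C)(C)C)/C=C(\C)C[C@H](O[Si](CC)(CC)CC)/C=C(\C)C[C@@H]2O[Si](CC)(CC)CC | intermediate
19 | diethyl (1S,2R,3E,6S,7E,10S,11E,14S)-6-(tert-butyldimethylsilyloxy)-15-(4,4,5,5-tetramethyl-1,3,2-dioxaborolan-2-yl)-10,14-bis(triethylsilyloxy)-16-norcembra-3,7,11,15(17)-tetraen-2-yl phosphate | C=C(B1OC(C)(C)C(C)(C)O1)[C@@H]2[C@H](OP(=O)(OCC)OCC)/C=C(\C)C[C@H](O[Si](C)(C)C(C)(C)C)/C=C(\C)C[C@H](O[Si](CC)(CC)CC)/C=C(\C)C[C@@H]2O[Si](CC)(CC)CC | intermediate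
20 | potassium (1S,2R,3E,6S,7E,10S,11E,14S)-6-(tert-butyldimethylsilyloxy)-2-(diethoxyphosphoryloxy)-10,14-bis(triethylsilyloxy)cembra-3,7,11,15(17)-tetraen-16-oate | C=C(C(=O)[O-])[C@@H]2[C@H](OP(=O)(OCC)OCC)/C=C(\C)C[C@H](O[Si](C)(C)C(C)(C)C)/C=C(\C)C[C@H](O[Si](CC)(CC)CC)/C=C(\C)C[C@@H]2O[Si](CC)(CC)CC.[K+] | intermediate
21 | (1R,2S,3E,6S,7E,10S,11E,14S)-6-(tert-butyldimethylsilyloxy)-10,14-bis(triethylsilyloxy)cembra-3,7,11,15(17)-tetraen-16,2-olide | C=C1C(=O)O[C@H]2/C=C(\C)C[C@H](O[Si](C)(C)C(C)(C)C)/C=C(\C)C[C@H](O[Si](CC)(CC)CC)/C=C(\C)C[C@H](O[Si](CC)(CC)CC)[C@H]12 | intermediate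
22 | (1S,2S,3E,6S,7E,10S,11E,14S)-6-(tert-butyldimethylsilyloxy)-10,14-dihydroxycembra-3,7,11,15(17)-tetraen-16,2-olide | C=C1C(=O)O[C@H]2/C=C(\C)C[C@H](O[Si](C)(C)C(C)(C)C)/C=C(\C)C[C@H](O)/C=C(\C)C[C@H](O)[C@H]12 | intermediate
23 | (1S,2S,3E,6S,7E,10S,11E,14S)-10,14-diacetoxy-6-(tert-butyldimethylsilyloxy)cembra-3,7,11,15(17)-tetraen-16,2-olide | C=C1C(=O)O[C@H]2/C=C(\C)C[C@H](O[Si](C)(C)C(C)(C)C)/C=C(\C)C[C@H](OC(C)=O)/C=C(\C)C[C@H](OC(C)=O)[C@H]12 | intermediate
24 | CNP0418981.1, (1S,2S,3E,6S,7E,10S,11E,14S)-10,14-diacetoxy-6-hydroxycembra-3,7,11,15(17)-tetraen-16,2-olide | C=C1C(=O)O[C@H]2/C=C(\C)C[C@H](O)/C=C(\C)C[C@H](OC(C)=O)/C=C(\C)C[C@H](OC(C)=O)[C@H]12 | target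

**Summary**
Total step count: 19.
Longest linear sequence: 19 steps (1 → 3 → 4 → 6 → … → 24); 17 steps from aldehyde 5.

Three steps most likely to fail:

Step 13. The diboron may add across the internal instead of the terminal C=C of the allene, or the Z geometry may erode, which would misplace the allylic boron. Fallback: the sequence sets out from 15, which is reduced with DIBAL-H to the allenyl enal F1. At high dilution a copper(I)–NHC catalyst with NaOt-Bu and B2pin2 should add Cu–B across the terminal C=C, boron going to the central carbon as is inherent to borylcupration. The 2-boryl allylcopper should then add through its γ-carbon to the tethered aldehyde, and work-up returns to the route at 18.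

Step 14. Ring closure of the hindered pinacol allylboronate may be slow, allowing intermolecular allylboration (oligomerisation) or eroding facial selectivity at C1. Fallback: the sequence sets out from 15, reduced as above to the allenyl enal F2. Bromoboration of the allene with B-bromo-9-borabicyclo[3.3.1]nonane at −78 °C under high dilution (bromine to the central carbon) should give a dialkyl(2-bromoallyl)borane, which is far more reactive than a boronate and should close the ring at low temperature to the macrocyclic 2-bromovinyl carbinol F3. Miyaura borylation (B2pin2, PdCl2(dppf), KOAc, dioxane) then returns to the route at 18.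

Step 16. The allylic phosphate may ionise or eliminate before the carboxylate attacks (loss of stereospecificity at C2, diene formation), the alkenylcopper may undergo allylic substitution, or the boronate may protodeboronate. Fallback: the sequence sets out from 18. Mitsunobu inversion with benzoic acid (PPh3, DIAD) should give the C2-epimeric benzoate F4. Copper-catalysed carboxylation under the conditions of step 16 with acidic work-up should give the acrylic acid F5. Pd(PPh3)4/Et3N should then ionise the allylic benzoate, and the carboxylate should close the lactone with net retention (double inversion), returning to the route at 21.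

Further compounds
F1 | step 13 | (2E,5S,6E,9S,10E,13S)-5-(tert-butyldimethylsilyloxy)-3,7,11-trimethyl-9,13-bis(triethylsilyloxy)hexadeca-2,6,10,14,15-pentaenal | C=C=C[C@@H](O[Si](CC)(CC)CC)C/C(C)=C/[C@@H](O[Si](CC)(CC)CC)C/C(C)=C/[C@@H](O[Si](C)(C)C(C)(C)C)C/C(C)=C/C=O
F2 | step 14 | (2E,5S,6E,9S,10E,13S)-5-(tert-butyldimethylsilyloxy)-3,7,11-trimethyl-9,13-bis(triethylsilyloxy)hexadeca-2,6,10,14,15-pentaenal | C=C=C[C@@H](O[Si](CC)(CC)CC)C/C(C)=C/[C@@H](O[Si](CC)(CC)CC)C/C(C)=C/[C@@H](O[Si](C)(C)C(C)(C)C)C/C(C)=C/C=O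
F3 | step 14 | (1R,2R,3E,6S,7E,10S,11E,14S)-15-bromo-6-(tert-butyldimethylsilyloxy)-10,14-bis(triethylsilyloxy)-16-norcembra-3,7,11,15(17)-tetraen-2-ol | C=C(Br)[C@@H]2[C@H](O)/C=C(\C)C[C@H](O[Si](C)(C)C(C)(C)C)/C=C(\C)C[C@H](O[Si](CC)(CC)CC)/C=C(\C)C[C@@H]2O[Si](CC)(CC)CC
F4 | step 16 | (1R,2S,3E,6S,7E,10S,11E,14S)-6-(tert-butyldimethylsilyloxy)-15-(4,4,5,5-tetramethyl-1,3,2-dioxaborolan-2-yl)-10,14-bis(triethylsilyloxy)-16-norcembra-3,7,11,15(17)-tetraen-2-yl benzoate | C=C(B1OC(C)(C)C(C)(C)O1)[C@@H]2[C@@H](OC(=O)c3ccccc3)/C=C(\C)C[C@H](O[Si](C)(C)C(C)(C)C)/C=C(\C)C[C@H](O[Si](CC)(CC)CC)/C=C(\C)C[C@@H]2O[Si](CC)(CC)CC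
F5 | step 16 | (1R,2S,3E,6S,7E,10S,11E,14S)-2-(benzoyloxy)-6-(tert-butyldimethylsilyloxy)-10,14-bis(triethylsilyloxy)cembra-3,7,11,15(17)-tetraen-16-oic acid | C=C(C(=O)O)[C@@H]2[C@@H](OC(=O)c3ccccc3)/C=C(\C)C[C@H](O[Si](C)(C)C(C)(C)C)/C=C(\C)C[C@H](O[Si](CC)(CC)CC)/C=C(\C)C[C@@H]2O[Si](CC)(CC)CC
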